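**Retrosynthetic overview**
1. Target ⇐ acetylation of the axial C6–OH and unmasking of the (12E)-diene by cheletropic loss of SO2 from a 3-sulfolene; the axial C6–O ⇐ 7-en-6-one by hydride delivery anti to the C10 methyl.
2. C6=O and C17–OAc ⇐ two allylic C–H oxidations of a single Δ7 olefin (C17 first, then C6).
3. Decalin ⇐ one proton-initiated, catalyst-controlled bicyclization of the complete acyclic C20 chain (diene masked as sulfolene): ring A (C4–C5) first, ring B (C10–C9) second, ended by loss of H-7; this sets C5, C9 and C10 together.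
4. Acyclic chain ⇐ (2E,6E)-farnesyl bromide + 3-methyl-3-sulfolene (α-sulfonyl alkylation).

Assumption and conventions: labdane numbering is used, and "12,15-sulfolene" means that C12–C15 form a 3-methyl-2,5-dihydrothiophene 1,1-dioxide ring (SO2 between C12 and C15, C13=C14). Compounds 3–9 are carried as about 1:1 mixtures of epimers at C12, which is left undefined in their SMILES and disappears in step 6. Changes of R/S descriptors along the route at C9 and C10 are CIP-priority changes only. (2E,6E)-Farnesyl bromide is bought as such.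

**Step 1**
Reactants: 1 (2E,6E)-farnesyl bromide; 2 3-methyl-3-sulfolene (3-methyl-2,5-dihydrothiophene 1,1-dioxide)
Product: 3 2-[(2E,6E)-farnesyl]-3-methyl-3-sulfolene (masked (3E,6E,10E)-α-springene; racemic at ring C2)
Conditions: LiHMDS (1.1 equiv) added to 1 + 2 (1.2 equiv), THF–HMPA 4:1, −78 °C; aq. NH4Cl
Reagents that add atoms: none
Why: α-Sulfonyl carbanion alkylation (SN2) under in-situ-quench conditions: LiHMDS deprotonates 2 mainly at C2 (next to the methyl-bearing olefin carbon) and the anion is trapped at once by the allylic bromide before it can ring-open; the new ring stereocentre forms racemic and is erased in step 6, and the two E-olefins of 1 are untouched.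

**Step 2**
Reactants: 3 2-[(2E,6E)-farnesyl]-3-methyl-3-sulfolene
Product: 4 (5R,9R,10R)-labd-7-ene 12,15-sulfolene (trans-decalin, H-5 and H-9 both anti to the C10 methyl)
Conditions: confined chiral imidodiphosphorimidate (IDPi) Brønsted acid (5 mol %, the antipode that gives the 5R,10R series, fixed in a pilot run), (CF3)3COH, −10 → 0 °C
Reagents that add atoms: none
Why: Proposed new method: the confined acid protonates the terminal isopropylidene inside its chiral pocket and the chair–chair folded chain closes C4–C5 and then C10–C9 by anti additions across the two E-olefins (Stork–Eschenmoser cationic polyene cyclization), which fixes the trans ring fusion and the equatorial C9 side chain and, through the catalyst antipode, the (5R,9R,10R) configuration; the C8 cation has no internal nucleophile and the last olefin is switched off by the sulfone, so it loses axial H-7 to the catalyst anion, giving the Δ7 olefin and turning the acid over; the closest known reactions are the IDPi-catalysed bicyclization of homofarnesol to ambrox-type ethers (OH-terminated) and superacid cyclizations of farnesyl sulfones to Δ7-drimenyl sulfones.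

**Step 3**
Reactants: 4 (5R,9R,10R)-labd-7-ene 12,15-sulfolene
Product: 6 (5R,9S,10R)-17-acetoxylabd-7-ene 12,15-sulfolene, via allylic alcohol 5 (not isolated)
Conditions: SeO2 (0.2 equiv), t-BuOOH (1.2 equiv), CH2Cl2, 0 °C → rt; then pyridine, Ac2O, DMAP (cat.), rt, same flask
Reagents that add atoms: selenium dioxide O=[Se]=O (delivers the oxygen and is re-formed by tert-butyl hydroperoxide CC(C)(C)OO); acetic anhydride CC(=O)OC(C)=O
Why: Sharpless SeO2/t-BuOOH allylic oxidation (ene reaction, then [2,3]-sigmatropic shift) acts on the only electron-rich olefin, at its more substituted end and on CH3 rather than the shielded C9 methine, so C17 is hydroxylated with Δ7 kept; DMAP-catalysed acetylation in the same flask caps the alcohol; no stereocentre is formed or touched.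

**Step 4**
Reactants: 6 (5R,9S,10R)-17-acetoxylabd-7-ene 12,15-sulfolene
Product: 7 (5R,9S,10S)-17-acetoxy-6-oxolabd-7-ene 12,15-sulfolene
Conditions: Rh2(cap)4 (1 mol %), t-BuOOH (70 % aq., 5 equiv), ClCH2CH2Cl, 40 °C
Reagents that add atoms: tert-butyl hydroperoxide CC(C)(C)OO
Why: Dirhodium-caprolactamate/t-BuOOH allylic C–H oxidation (tert-butylperoxyl radical chain): hydrogen is abstracted from the only unhindered allylic CH2 (C6) and the mixed peroxide collapses to the conjugated 7-en-6-one; C9–H is shielded by the quaternary C10, the sulfolene C–H bonds are electron-poor, and C5 already has the stable trans-fused configuration.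

**Step 5**
Reactants: 7 (5R,9S,10S)-17-acetoxy-6-oxolabd-7-ene 12,15-sulfolene
Product: 8 (5R,6S,9S,10S)-17-acetoxy-6-hydroxylabd-7-ene 12,15-sulfolene (6-OH axial, cis to the C10 methyl)
Conditions: NaBH4, CeCl3·7H2O, MeOH, −78 → −20 °C
Reagents that add atoms: none
Why: Luche 1,2-reduction: hydride attacks C6 from the face anti to the two syn-axial methyls (C10–CH3 and the axial C4–CH3), giving the axial alcohol cis to the C10 methyl (6S); the primary acetate and the sulfolene survive at low temperature.

**Step 6**
Reactants: 8 (5R,6S,9S,10S)-17-acetoxy-6-hydroxylabd-7-ene 12,15-sulfolene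
Product: 10 (5R,6S,9S,10S)-labda-7,12E,14-triene-6,17-diyl diacetate (target), via sulfolene diacetate 9 (not isolated)
Conditions: Ac2O, DMAP (cat.), pyridine, rt; then 115 °C (reflux), 1–2 h
Reagents that add atoms: acetic anhydride CC(=O)OC(C)=O
Why: DMAP-catalysed acetylation of the hindered axial alcohol, then thermal cheletropic extrusion of SO2 (retro-[4+1], disrotatory) in which the C12 substituent rotates outward, so both C12 epimers give only the (12E)-diene; pyridine buffers the SO2 and no ring stereocentre is involved.

**Compound list**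
1 | (2E,6E)-farnesyl bromide, (2E,6E)-1-bromo-3,7,11-trimethyldodeca-2,6,10-triene | CC(C)=CCC/C(C)=C/CC/C(C)=C/CBr | starting material
2 | 3-methyl-3-sulfolene, 3-methyl-2,5-dihydrothiophene 1,1-dioxide | CC1=CCS(=O)(=O)C1 | starting material
3 | 3-methyl-2-[(2E,6E)-3,7,11-trimethyldodeca-2,6,10-trien-1-yl]-2,5-dihydrothiophene 1,1-dioxide | CC(C)=CCC/C(C)=C/CC/C(C)=C/CC1C(C)=CCS1(=O)=O | intermediate
4 | 3-methyl-2-{[(1R,4aR,8aR)-2,5,5,8a-tetramethyl-1,4,4a,5,6,7,8,8a-octahydronaphthalen-1-yl]methyl}-2,5-dihydrothiophene 1,1-dioxide | CC1=CCS(=O)(=O)C1C[C@@H]2C(C)=CC[C@@H]3C(C)(C)CCC[C@@]23C | intermediate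
5 | {(1S,4aR,8aR)-5,5,8a-trimethyl-1-[(3-methyl-1,1-dioxo-2,5-dihydrothiophen-2-yl)methyl]-1,4,4a,5,6,7,8,8a-octahydronaphthalen-2-yl}methanol | CC1=CCS(=O)(=O)C1C[C@@H]2C(CO)=CC[C@@H]3C(C)(C)CCC[C@@]23C | intermediate (not isolated)
6 | {(1S,4aR,8aR)-5,5,8a-trimethyl-1-[(3-methyl-1,1-dioxo-2,5-dihydrothiophen-2-yl)methyl]-1,4,4a,5,6,7,8,8a-octahydronaphthalen-2-yl}methyl acetate | CC1=CCS(=O)(=O)C1C[C@@H]2C(COC(C)=O)=CC[C@@H]3C(C)(C)CCC[C@@]23C | intermediate
7 | {(1S,4aR,8aS)-5,5,8a-trimethyl-1-[(3-methyl-1,1-dioxo-2,5-dihydrothiophen-2-yl)methyl]-4-oxo-1,4,4a,5,6,7,8,8a-octahydronaphthalen-2-yl}methyl acetate | CC1=CCS(=O)(=O)C1C[C@@H]2C(COC(C)=O)=CC(=O)[C@@H]3C(C)(C)CCC[C@@]23C | intermediate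
8 | {(1S,4S,4aR,8aS)-4-hydroxy-5,5,8a-trimethyl-1-[(3-methyl-1,1-dioxo-2,5-dihydrothiophen-2-yl)methyl]-1,4,4a,5,6,7,8,8a-octahydronaphthalen-2-yl}methyl acetate | CC1=CCS(=O)(=O)C1C[C@@H]2C(COC(C)=O)=C[C@H](O)[C@@H]3C(C)(C)CCC[C@@]23C | intermediate
9 | {(1S,4S,4aR,8aS)-4-acetoxy-5,5,8a-trimethyl-1-[(3-methyl-1,1-dioxo-2,5-dihydrothiophen-2-yl)methyl]-1,4,4a,5,6,7,8,8a-octahydronaphthalen-2-yl}methyl acetate | CC1=CCS(=O)(=O)C1C[C@@H]2C(COC(C)=O)=C[C@H](OC(C)=O)[C@@H]3C(C)(C)CCC[C@@]23C | intermediate (not isolated)
10 | {(1S,4S,4aR,8aS)-4-acetoxy-5,5,8a-trimethyl-1-[(2E)-3-methylpenta-2,4-dien-1-yl]-1,4,4a,5,6,7,8,8a-octahydronaphthalen-2-yl}methyl acetate | C=C/C(C)=C/C[C@@H]1C(COC(C)=O)=C[C@H](OC(C)=O)[C@@H]2C(C)(C)CCC[C@@]12C | target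

**Step count**
Total: 6 steps. Longest linear sequence: 6 steps (1/2 → 10).

**Steps most likely to fail, with fallbacks**

Step 2 is the largest risk. The substrate has no terminating nucleophile, so the enantioselectivity, the completeness of the second ring closure and the Δ7/Δ8(17)/Δ8 olefin ratio are unproven. The fallback sets out from 3 and splits the cyclization in two. A chiral Lewis-acid-assisted Brønsted acid (BINOL mono-(o-fluorobenzyl) ether·SnCl4, toluene, −78 °C) performs only the enantio-determining protonation and ring-A closure, giving the monocyclic (R)-α-cyclo olefin F1. Ring B is then closed under substrate control with an achiral superacid (FSO3H, 2-nitropropane, −78 °C): re-protonation of the ring olefin regenerates the C10 cation, the existing C5 centre steers the chair-like closure, and loss of H-7 gives the Δ7 olefin. The sequence comes back to the route at 4.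

Step 3 is the second risk. SeO2 may attack the C9 methine or C6 instead of C17, or run on to the 17-aldehyde, which would not be acetylated. The fallback sets out from 4 and replaces C–H hydroxylation by an olefin transposition pair. Ene-type allylic chlorination (Ca(OCl)2, solid CO2, CH2Cl2–H2O, 0 °C) puts chlorine axially on C7 from the face anti to the C10 methyl and moves the double bond to C8=C17, giving the 7-chloro-8(17)-ene F2. SN2′ displacement at the exocyclic CH2 with CsOAc (DMF, 40 °C) moves the olefin back to Δ7 and comes back to the route at 6, without passing through 5.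

Step 4 is the third risk. The peroxyl-radical oxidation may stall on the acetoxy-substituted olefin, stop at mixed peroxides or touch C9–H. The fallback sets out from 6 and installs the C6 oxygen by palladium chemistry instead of C–H oxidation and reduction. Pd(0)-catalysed 1,4-elimination of the allylic acetate (Pd(OAc)2, PPh3, dioxane, 80 °C; only H-6 is available for β-elimination) gives the semicyclic 6,8(17)-diene F3. Pd(II)-catalysed 1,4-diacetoxylation (Pd(OAc)2 cat., p-benzoquinone, LiOAc, LiCl cat., AcOH, rt) then adds acetate to C17 and, after Pd has bound the face anti to the C10 methyl, chloride-enforced external acetate attack anti to palladium places the C6 acetate axial and cis to the C10 methyl. This comes back to the route at 9, which is heated in pyridine as in the second half of step 6; steps 4 and 5 are bypassed. The facial outcome at C6 is the uncertain point of this fallback.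

**Further compounds**
F1 | step 2 | 3-methyl-2-{(2E)-3-methyl-5-[(1R)-2,6,6-trimethylcyclohex-2-en-1-yl]pent-2-en-1-yl}-2,5-dihydrothiophene 1,1-dioxide | CC1=CCS(=O)(=O)C1C/C=C(\C)CC[C@H]2C(C)=CCCC2(C)C
F2 | step 3 | 2-{[(1S,3S,4aR,8aR)-3-chloro-5,5,8a-trimethyl-2-methylidenedecahydronaphthalen-1-yl]methyl}-3-methyl-2,5-dihydrothiophene 1,1-dioxide | CC1=CCS(=O)(=O)C1C[C@@H]2C(=C)[C@@H](Cl)C[C@@H]3C(C)(C)CCC[C@@]23C
F3 | step 4 | 3-methyl-2-{[(1R,4aR,8aS)-5,5,8a-trimethyl-2-methylidene-1,2,4a,5,6,7,8,8a-octahydronaphthalen-1-yl]methyl}-2,5-dihydrothiophene 1,1-dioxide | CC1=CCS(=O)(=O)C1C[C@@H]2C(=C)C=C[C@@H]3C(C)(C)CCC[C@@]23C
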